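**Plan**

- Retrosynthesis: the two sulfate O–S bonds at O7 and O3' are cut first (back to diosmetin and its 5,7,3'-tribenzyl ether), then the C2–C1' bond between ring C and ring B, and last the O1–C2 and C2–C3 bonds of ring C.
- The C2–C1' cut rests on the enone C2=C3–C4=O of ring C: C2, the carbon next to O1, is its electrophilic β carbon, so an aryl group on palladium adds there and the double bond is then restored.
- Forward: ring A is bought as 2,4,6-trihydroxyacetophenone and dibenzylated; ring C is closed on it with a one-carbon formamide acetal; ring B, bought as the arylboronic acid with 3'-O-benzyl and 4'-O-methyl already in place, is joined last at C2.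
- Hydrogenolysis then frees O5, O7 and O3', and sulfation takes O7 and O3' while the 5-hydroxyl, hydrogen-bonded to C4=O, stays free.
- The target has no stereocentre and no stereogenic double bond; only site selectivity (C2 over C3, O7 and O3' over O5) has to be controlled.

Key step: step 3

Remark on the chemistry: the target is taken in the free-acid form drawn (two O–SO3H groups). Because aryl hydrogen sulfates hydrolyse readily, the sulfation product would be purified as its ammonium salt and brought to the acid form by cold cation exchange at the very end.

**Route**

Step 1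
Reactants: 1 2,4,6-trihydroxyacetophenone
Product: 2 1-[2,4-bis(benzyloxy)-6-hydroxyphenyl]ethan-1-one
Conditions: BnBr (2.1 equiv), K2CO3 (2.2 equiv), DMF, 0 °C to rt
Reagents that add atoms: benzyl bromide, BrCc1ccccc1
Why: Williamson ether synthesis: the 4-hydroxyl and one of the two equivalent ortho hydroxyls are benzylated, after which the last ortho hydroxyl is locked in a hydrogen bond to the acetyl C=O and, being the least acidic and least nucleophilic oxygen, should stay free with two equivalents of benzyl bromide.

Step 2
Reactants: 2 1-[2,4-bis(benzyloxy)-6-hydroxyphenyl]ethan-1-one; 3 N,N-dimethylformamide dimethyl acetal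
Product: 5 chromone 5,7-bis(benzyloxy)-4H-chromen-4-one, via enaminone 4 (not isolated)
Conditions: 3 (2 equiv), toluene, 95 °C; evaporate; conc. HCl, CH2Cl2, 40 °C
Reagents that add atoms: none
Why: Enaminone condensation of the acetyl methyl group with the formamide acetal, followed by acid-promoted addition–elimination cyclisation (the phenol oxygen adds to the enaminone β carbon and dimethylamine leaves), is the standard chromone synthesis from 2-hydroxyacetophenones and closes ring C without touching the benzyl ethers.

Step 3
Reactants: 5 5,7-bis(benzyloxy)-4H-chromen-4-one; 6 [3-(benzyloxy)-4-methoxyphenyl]boronic acid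
Product: 7 5,7-bis(benzyloxy)-2-[3-(benzyloxy)-4-methoxyphenyl]-4H-chromen-4-one (5,7,3'-tri-O-benzyldiosmetin)
Conditions: 6 (2.5 equiv), Pd(O2CCF3)2 (10 mol %), Fe(O3SCF3)3 (10 mol %), DDQ (20 mol %), KNO2 (20 mol %), O2 (1 atm), DMF, 60 °C
Reagents that add atoms: none
Why: Transmetalation of boronic acid 6 to Pd(O2CCF3)2 gives an aryl complex of divalent palladium which, with the C4 carbonyl activated by the Lewis acid Fe(O3SCF3)3, adds syn across C2=C3 of chromone 5, the aryl group going to C2 and palladium to C3, the α carbon of the C4 ketone. The C3-bound palladium enolate equilibrates through its oxygen-bound form, which brings palladium syn to the hydrogen on C2 and allows β-hydride elimination that restores the C2=C3 bond; DDQ, turned over by KNO2 and O2, returns zerovalent palladium to the divalent state. The closest known reaction type is the oxidative boron Heck arylation of chromones with arylboronic acids, a known way from chromones to flavones. No ring closes and no stereocentre remains, because the sp3 centres at C2 and C3 exist only in the palladium intermediates. The step needs C2 over C3 selectivity, which the polarisation of the O1–C2=C3–C4=O vinylogous ester secures: only aryl delivery to C2 leaves a stabilised palladium enolate. Neither partner carries a halide, the benzyl and methyl ethers are inert, and the excess of 6 covers losses to protodeboronation and homocoupling.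

Step 4
Reactants: 7 5,7-bis(benzyloxy)-2-[3-(benzyloxy)-4-methoxyphenyl]-4H-chromen-4-one
Product: 8 diosmetin (5,7-dihydroxy-2-(3-hydroxy-4-methoxyphenyl)-4H-chromen-4-one)
Conditions: H2 (1 atm), 10% Pd/C, THF/MeOH 1:1, rt
Reagents that add atoms: none
Why: Catalytic hydrogenolysis over Pd/C cleaves the three benzylic C–O bonds, while the aryl methyl ether is inert and the C2=C3 bond, part of the conjugated γ-pyrone of the flavone, should not be reduced at one atmosphere and room temperature.

Step 5
Reactants: 8 diosmetin
Product: 9 luteolin 4'-methyl ether 7,3'-disulfate (5-hydroxy-2-[4-methoxy-3-(sulfooxy)phenyl]-4-oxo-4H-chromen-7-yl hydrogen sulfate)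
Conditions: SO3·NMe3 (5 equiv), Et3N, DMA, 60 °C; Sephadex LH-20 (MeOH/H2O); then Dowex 50W (H+ form), H2O, 0 °C, freeze-drying
Reagents that add atoms: sulfur trioxide–trimethylamine complex, C[N+](C)(C)S(=O)(=O)[O-]
Why: O-Sulfonation of phenols with a sulfur trioxide–amine complex: the acidic 7-hydroxyl (vinylogous to C4=O) and the 3'-phenol are sulfated, whereas the 5-hydroxyl, tied to C4=O in a six-membered hydrogen bond, is the least nucleophilic oxygen and should stay free with a limited excess of reagent at moderate temperature, and cold cation exchange then gives the acid form.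

**Compound list**

1 | 2,4,6-trihydroxyacetophenone | CC(=O)c1c(O)cc(O)cc1O | starting material
2 | 1-[2,4-bis(benzyloxy)-6-hydroxyphenyl]ethan-1-one | CC(=O)c1c(O)cc(OCc2ccccc2)cc1OCc1ccccc1 | intermediate
3 | N,N-dimethylformamide dimethyl acetal | COC(OC)N(C)C | starting material
4 | (E)-1-[2,4-bis(benzyloxy)-6-hydroxyphenyl]-3-(dimethylamino)prop-2-en-1-one | CN(C)/C=C/C(=O)c1c(O)cc(OCc2ccccc2)cc1OCc1ccccc1 | intermediate
5 | 5,7-bis(benzyloxy)-4H-chromen-4-one | O=c1ccoc2cc(OCc3ccccc3)cc(OCc3ccccc3)c12 | intermediate
6 | [3-(benzyloxy)-4-methoxyphenyl]boronic acid | COc1ccc(B(O)O)cc1OCc1ccccc1 | starting material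
7 | 5,7-bis(benzyloxy)-2-[3-(benzyloxy)-4-methoxyphenyl]-4H-chromen-4-one | COc1ccc(-c2cc(=O)c3c(OCc4ccccc4)cc(OCc4ccccc4)cc3o2)cc1OCc1ccccc1 | intermediate
8 | diosmetin, 5,7-dihydroxy-2-(3-hydroxy-4-methoxyphenyl)-4H-chromen-4-one | COc1ccc(-c2cc(=O)c3c(O)cc(O)cc3o2)cc1O | intermediate
9 | luteolin 4'-methyl ether 7,3'-disulfate | COc1ccc(-c2cc(=O)c3c(O)cc(OS(=O)(=O)O)cc3o2)cc1OS(=O)(=O)O | target

**Count and risks**

Total step count: 5. Longest linear sequence: 5 steps (1 → 2 → 5 → 7 → 8 → 9); boronic acid 6 and acetal 3 enter as purchased.

Steps most likely to fail:

Step 3. The electron-rich boronic acid may be lost to protodeboronation and oxidative homocoupling before it reaches the chromone. Protonolysis of the palladium enolate may also compete with β-hydride elimination, and the catalyst may fall out as palladium metal. The fallback gives up the late C2–C1' coupling and builds ring C after the two aryl parts are joined. It sets out from compound 2, which is condensed with commercial 3-(benzyloxy)-4-methoxybenzaldehyde (KOH, EtOH, rt, Claisen–Schmidt condensation) to the chalcone (E)-1-[2,4-bis(benzyloxy)-6-hydroxyphenyl]-3-[3-(benzyloxy)-4-methoxyphenyl]prop-2-en-1-one F1. Oxidative cyclisation of this chalcone with catalytic I2 in DMSO at 130 °C should close ring C and give the flavone, so the fallback comes back to the route at compound 7.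

Step 5. Sulfation may stop short at the 3'-hydroxyl, which is flanked by the methoxy group, or run on to the 5-hydroxyl. The aryl sulfates may also hydrolyse during the acidic ion exchange. The fallback installs masked, neutral sulfates that can be purified on silica and unmasks them afterwards. It sets out from compound 8, which is treated with 2,2,2-trichloroethyl chlorosulfate, Et3N and DMAP in THF (0 °C to rt) to give diosmetin 7,3'-bis(2,2,2-trichloroethyl sulfate) F2, separable by chromatography from mono- and tris-adducts. Reductive removal of both trichloroethyl groups (Zn dust, HCO2NH4, MeOH, rt) and cold cation exchange should then return the route to compound 9.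

Step 1. Site selectivity may be lost in the partial O-alkylation, with benzylation running on to the third oxygen, stopping at one ether, or going to ring carbon. The fallback replaces partial alkylation by exhaustive alkylation and a chelation-controlled removal of one group. It sets out from compound 1, which is fully benzylated (BnBr 3.5 equiv, K2CO3, DMF, 60 °C) to 1-[2,4,6-tris(benzyloxy)phenyl]ethan-1-one F3. MgBr2·OEt2 in toluene/Et2O at reflux should then cleave only one benzyl ether ortho to the acetyl group, because magnesium is held between the carbonyl and that ether oxygen and the resulting phenoxide chelate protects the second ortho ether. The fallback comes back to the route at compound 2.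

**Further compounds**

F1 | step 3 | (E)-1-[2,4-bis(benzyloxy)-6-hydroxyphenyl]-3-[3-(benzyloxy)-4-methoxyphenyl]prop-2-en-1-one | COc1ccc(/C=C/C(=O)c2c(O)cc(OCc3ccccc3)cc2OCc2ccccc2)cc1OCc1ccccc1
F2 | step 5 | diosmetin 7,3'-bis(2,2,2-trichloroethyl sulfate) | COc1ccc(-c2cc(=O)c3c(O)cc(OS(=O)(=O)OCC(Cl)(Cl)Cl)cc3o2)cc1OS(=O)(=O)OCC(Cl)(Cl)Cl
F3 | step 1 | 1-[2,4,6-tris(benzyloxy)phenyl]ethan-1-one | CC(=O)c1c(OCc2ccccc2)cc(OCc2ccccc2)cc1OCc1ccccc1
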